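**Retrosynthetic overview**
- Menaquinone-8 ⇒ menadione + all-E-octaprenyl(trimethyl)stannane: the ring C3–C1′ bond is made last by a Lewis-acid-mediated conjugate (Michael-type) allylation of the quinone, followed by re-oxidation of the hydroquinone.
- Octaprenyl stannane ⇒ all-E-octaprenol ⇒ C20 + C20: α-lithio geranylgeranyl phenyl sulfone + ω-bromo-geranylgeranyl silyl ether, then Pd-catalysed reductive desulfonylation.
- Both C20 halves ⇒ one common intermediate, geranylgeranyl TBDPS ether, made the same way from two geraniol units (C10 sulfone + ω-bromo C10 silyl ether); ω-functionalisation by SeO2 allylic oxidation.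
- Rings: none is formed; the naphthoquinone bicycle is bought intact as menadione. All seven E-alkenes come from (E)-geraniol and are retained.

Assumption: menaquinone-8 has no stereogenic centre, so "single enantiomer" is read as the single all-E geometric isomer.

**Route**

Step 1
Reactants: 1 geraniol
Product: 2 geranyl TBDPS ether
Conditions: TBDPSCl, imidazole, DMF, 0 °C → rt
Reagents that add atoms: tert-butyl(chloro)diphenylsilane, CC(C)(C)[Si](Cl)(c1ccccc1)c1ccccc1
Why: Standard imidazole-promoted silylation of a primary alcohol gives a robust, UV-active ether that survives SeO2, Appel, organolithium and hydride conditions.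

Step 2
Reactants: 2 geranyl TBDPS ether
Product: 3 (2E,6E)-8-hydroxygeranyl TBDPS ether
Conditions: SeO2 (0.2 equiv), t-BuOOH (3 equiv), salicylic acid (0.1 equiv), CH2Cl2, 0 °C → rt; stopped at partial conversion, 2 recycled
Reagents that add atoms: tert-butyl hydroperoxide, CC(C)(C)OO (source of the new oxygen atom, relayed through catalytic SeO2, O=[Se]=O)
Why: Sharpless catalytic SeO2 allylic oxidation (ene reaction, then [2,3]-sigmatropic shift) hydroxylates the E-methyl of the terminal, most electron-rich alkene and sets the 6E allylic alcohol geometry, the C2 alkene being deactivated by the allylic silyloxy group.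

Step 3
Reactants: 3 (2E,6E)-8-hydroxygeranyl TBDPS ether
Product: 4 (2E,6E)-8-bromogeranyl TBDPS ether
Conditions: CBr4, PPh3, CH2Cl2, 0 °C
Reagents that add atoms: carbon tetrabromide, BrC(Br)(Br)Br
Why: Appel bromination displaces the primary allylic alkoxyphosphonium by SN2 under neutral conditions, without allylic transposition or E/Z loss.

Step 4
Reactants: 1 geraniol
Product: 5 geranyl bromide
Conditions: PBr3 (0.4 equiv), Et2O, −10 °C
Reagents that add atoms: phosphorus tribromide, BrP(Br)Br
Why: Low-temperature bromination of the primary allylic alcohol through its phosphite ester is the standard E-retentive route to geranyl bromide.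

Step 5
Reactants: 5 geranyl bromide
Product: 6 geranyl phenyl sulfone
Conditions: PhSO2Na, DMF, rt
Reagents that add atoms: sodium benzenesulfinate, [Na+].[O-]S(=O)c1ccccc1
Why: SN2 S-alkylation of the soft sulfinate at the primary allylic carbon gives the allylic sulfone with the 2E alkene untouched.

Step 6
Reactants: 6 geranyl phenyl sulfone; 4 (2E,6E)-8-bromogeranyl TBDPS ether
Product: 8 9-(phenylsulfonyl)geranylgeranyl TBDPS ether (racemic at C9), via α-lithio geranyl phenyl sulfone 7 (not isolated)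
Conditions: n-BuLi, THF, −78 °C; then 4, THF/DMPU, −78 → −20 °C
Reagents that add atoms: none
Why: Sulfone-stabilised allylic carbanion alkylation (Biellmann/Julia-type coupling) joins the units by SN2 at the primary allylic bromide without touching any alkene; the racemic C9 centre is erased in step 7.

Step 7
Reactants: 8 9-(phenylsulfonyl)geranylgeranyl TBDPS ether
Product: 9 (2E,6E,10E)-geranylgeranyl TBDPS ether
Conditions: PdCl2(dppp) (5 mol %), LiBHEt3 (2.2 equiv), THF, 0 °C
Reagents that add atoms: none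
Why: Pd-catalysed reductive desulfonylation ionises the allylic sulfone to a syn π-allyl and delivers hydride to the less substituted terminus, so the 10E trisubstituted alkene stays in place with its geometry.

Step 8
Reactants: 9 (2E,6E,10E)-geranylgeranyl TBDPS ether
Product: 10 (2E,6E,10E)-geranylgeraniol
Conditions: TBAF, THF, rt
Reagents that add atoms: none
Why: Fluoride-driven Si–O cleavage frees the primary allylic alcohol under conditions inert to the polyene.

Step 9
Reactants: 10 (2E,6E,10E)-geranylgeraniol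
Product: 11 (2E,6E,10E)-geranylgeranyl bromide
Conditions: PBr3 (0.4 equiv), Et2O, 0 °C
Reagents that add atoms: phosphorus tribromide, BrP(Br)Br
Why: Same E-retentive primary allylic bromination as step 4.

Step 10
Reactants: 11 (2E,6E,10E)-geranylgeranyl bromide
Product: 12 (2E,6E,10E)-geranylgeranyl phenyl sulfone
Conditions: PhSO2Na, DMF, rt
Reagents that add atoms: sodium benzenesulfinate, [Na+].[O-]S(=O)c1ccccc1
Why: SN2 S-alkylation of sulfinate as in step 5 gives the C20 nucleophile precursor.

Step 11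
Reactants: 9 (2E,6E,10E)-geranylgeranyl TBDPS ether
Product: 13 (2E,6E,10E,14E)-16-hydroxygeranylgeranyl TBDPS ether
Conditions: SeO2 (0.2 equiv), t-BuOOH (3 equiv), salicylic acid (0.1 equiv), CH2Cl2, 0 °C → rt; stopped at partial conversion, 9 recycled
Reagents that add atoms: tert-butyl hydroperoxide, CC(C)(C)OO (source of the new oxygen atom, relayed through catalytic SeO2, O=[Se]=O)
Why: The same SeO2 ene/[2,3] allylic oxidation favours the E-methyl of the terminal gem-dimethyl alkene and sets the 14E geometry; the separable internal-oxidation by-products are accepted at partial conversion.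

Step 12
Reactants: 13 (2E,6E,10E,14E)-16-hydroxygeranylgeranyl TBDPS ether
Product: 14 (2E,6E,10E,14E)-16-bromogeranylgeranyl TBDPS ether
Conditions: CBr4, PPh3, CH2Cl2, 0 °C
Reagents that add atoms: carbon tetrabromide, BrC(Br)(Br)Br
Why: Appel bromination as in step 3, neutral and E-retentive.

Step 13
Reactants: 12 (2E,6E,10E)-geranylgeranyl phenyl sulfone; 14 (2E,6E,10E,14E)-16-bromogeranylgeranyl TBDPS ether
Product: 16 17-(phenylsulfonyl)-all-E-octaprenyl TBDPS ether (racemic at C17), via α-lithio geranylgeranyl phenyl sulfone 15 (not isolated)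
Conditions: n-BuLi, THF, −78 °C; then 14, THF/DMPU, −78 → −20 °C
Reagents that add atoms: none
Why: The same sulfone-carbanion SN2 alkylation as step 6 assembles the C40 chain; the racemic C17 centre is removed in step 14.

Step 14
Reactants: 16 17-(phenylsulfonyl)-all-E-octaprenyl TBDPS ether
Product: 17 all-E-octaprenyl TBDPS ether
Conditions: PdCl2(dppp) (5 mol %), LiBHEt3 (2.2 equiv), THF, 0 °C
Reagents that add atoms: none
Why: Pd-catalysed reductive desulfonylation as in step 7, with hydride delivered to the secondary π-allyl terminus so the 18E alkene is retained.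

Step 15
Reactants: 17 all-E-octaprenyl TBDPS ether
Product: 18 all-E-octaprenol
Conditions: TBAF, THF, rt
Reagents that add atoms: none
Why: Fluoride desilylation as in step 8.

Step 16
Reactants: 18 all-E-octaprenol
Product: 19 all-E-octaprenyl chloride
Conditions: NCS, Me2S, CH2Cl2, −40 → 0 °C
Reagents that add atoms: N-chlorosuccinimide, O=C1CCC(=O)N1Cl
Why: Corey–Kim chlorination displaces the alkoxysulfonium by chloride (SN2) under neutral conditions, without allylic transposition or loss of the 2E geometry.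

Step 17
Reactants: 19 all-E-octaprenyl chloride
Product: 20 all-E-octaprenyl(trimethyl)stannane
Conditions: Me3SnLi (from Me3SnCl, Li, THF), THF, −78 → −20 °C; filtration through neutral alumina (hexane)
Reagents that add atoms: trimethylstannyllithium, [Li][Sn](C)(C)C (made in the flask from chlorotrimethylstannane, C[Sn](C)(C)Cl, and lithium)
Why: SN2 stannylation of the primary allylic chloride by the soft stannyl anion gives the linear allylstannane with the 2E alkene intact.

Step 18
Reactants: 20 all-E-octaprenyl(trimethyl)stannane; 21 menadione (2-methyl-1,4-naphthoquinone)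
Product: 23 menaquinone-8, via menaquinol-8 22 (not isolated)
Conditions: BF3·OEt2 (2.5 equiv), CH2Cl2, −78 → −20 °C; aq. NaHCO3; then Ag2O, Et2O, rt, dark; crystallisation from acetone
Reagents that add atoms: none
Why: BF3-activated menadione takes up the allylstannane in a Naruta-type conjugate (Michael) allylation at its only unsubstituted enone carbon C3, transferring the linear 2′E-allyl unit with loss of Me3Sn, and Ag2O re-oxidises the hydroquinone to the quinone.

**Compound list**
1 | geraniol, (2E)-3,7-dimethylocta-2,6-dien-1-ol | CC(C)=CCC/C(C)=C/CO | starting material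
2 | geranyl TBDPS ether | CC(C)=CCC/C(C)=C/CO[Si](c1ccccc1)(c1ccccc1)C(C)(C)C | intermediate
3 | (2E,6E)-8-(tert-butyldiphenylsilyloxy)-2,6-dimethylocta-2,6-dien-1-ol | OC/C(C)=C/CC/C(C)=C/CO[Si](c1ccccc1)(c1ccccc1)C(C)(C)C | intermediate
4 | (2E,6E)-8-bromo-3,7-dimethylocta-2,6-dienyl TBDPS ether | BrC/C(C)=C/CC/C(C)=C/CO[Si](c1ccccc1)(c1ccccc1)C(C)(C)C | intermediate
5 | geranyl bromide | CC(C)=CCC/C(C)=C/CBr | intermediate
6 | geranyl phenyl sulfone | CC(C)=CCC/C(C)=C/CS(=O)(=O)c1ccccc1 | intermediate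
7 | α-lithio geranyl phenyl sulfone (not isolated) | CC(C)=CCC/C(C)=C/C([Li])S(=O)(=O)c1ccccc1 | intermediate
8 | (2E,6E,10E)-3,7,11,15-tetramethyl-9-(phenylsulfonyl)hexadeca-2,6,10,14-tetraenyl TBDPS ether, racemic at C9 | CC(C)=CCC/C(C)=C/C(C/C(C)=C/CC/C(C)=C/CO[Si](c1ccccc1)(c1ccccc1)C(C)(C)C)S(=O)(=O)c1ccccc1 | intermediate
9 | (2E,6E,10E)-geranylgeranyl TBDPS ether | CC(C)=CCC/C(C)=C/CC/C(C)=C/CC/C(C)=C/CO[Si](c1ccccc1)(c1ccccc1)C(C)(C)C | intermediate
10 | (2E,6E,10E)-geranylgeraniol | CC(C)=CCC/C(C)=C/CC/C(C)=C/CC/C(C)=C/CO | intermediate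
11 | (2E,6E,10E)-geranylgeranyl bromide | CC(C)=CCC/C(C)=C/CC/C(C)=C/CC/C(C)=C/CBr | intermediate
12 | (2E,6E,10E)-geranylgeranyl phenyl sulfone | CC(C)=CCC/C(C)=C/CC/C(C)=C/CC/C(C)=C/CS(=O)(=O)c1ccccc1 | intermediate
13 | (2E,6E,10E,14E)-16-(tert-butyldiphenylsilyloxy)-2,6,10,14-tetramethylhexadeca-2,6,10,14-tetraen-1-ol | OC/C(C)=C/CC/C(C)=C/CC/C(C)=C/CC/C(C)=C/CO[Si](c1ccccc1)(c1ccccc1)C(C)(C)C | intermediate
14 | (2E,6E,10E,14E)-16-bromo-3,7,11,15-tetramethylhexadeca-2,6,10,14-tetraenyl TBDPS ether | BrC/C(C)=C/CC/C(C)=C/CC/C(C)=C/CC/C(C)=C/CO[Si](c1ccccc1)(c1ccccc1)C(C)(C)C | intermediate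
15 | α-lithio geranylgeranyl phenyl sulfone (not isolated) | CC(C)=CCC/C(C)=C/CC/C(C)=C/CC/C(C)=C/C([Li])S(=O)(=O)c1ccccc1 | intermediate
16 | all-E-17-(phenylsulfonyl)octaprenyl TBDPS ether, racemic at C17 | CC(C)=CCC/C(C)=C/CC/C(C)=C/CC/C(C)=C/C(C/C(C)=C/CC/C(C)=C/CC/C(C)=C/CC/C(C)=C/CO[Si](c1ccccc1)(c1ccccc1)C(C)(C)C)S(=O)(=O)c1ccccc1 | intermediate
17 | all-E-octaprenyl TBDPS ether | CC(C)=CCC/C(C)=C/CC/C(C)=C/CC/C(C)=C/CC/C(C)=C/CC/C(C)=C/CC/C(C)=C/CC/C(C)=C/CO[Si](c1ccccc1)(c1ccccc1)C(C)(C)C | intermediate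
18 | all-E-octaprenol, (2E,6E,10E,14E,18E,22E,26E)-3,7,11,15,19,23,27,31-octamethyldotriaconta-2,6,10,14,18,22,26,30-octaen-1-ol | CC(C)=CCC/C(C)=C/CC/C(C)=C/CC/C(C)=C/CC/C(C)=C/CC/C(C)=C/CC/C(C)=C/CC/C(C)=C/CO | intermediate
19 | all-E-octaprenyl chloride | CC(C)=CCC/C(C)=C/CC/C(C)=C/CC/C(C)=C/CC/C(C)=C/CC/C(C)=C/CC/C(C)=C/CC/C(C)=C/CCl | intermediate
20 | all-E-octaprenyl(trimethyl)stannane | CC(C)=CCC/C(C)=C/CC/C(C)=C/CC/C(C)=C/CC/C(C)=C/CC/C(C)=C/CC/C(C)=C/CC/C(C)=C/C[Sn](C)(C)C | intermediate
21 | menadione, 2-methyl-1,4-naphthoquinone | CC1=CC(=O)c2ccccc2C1=O | starting material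
22 | menaquinol-8, 2-methyl-3-(all-E-octaprenyl)naphthalene-1,4-diol (not isolated) | CC(C)=CCC/C(C)=C/CC/C(C)=C/CC/C(C)=C/CC/C(C)=C/CC/C(C)=C/CC/C(C)=C/CC/C(C)=C/Cc1c(C)c(O)c2ccccc2c1O | intermediate
23 | menaquinone-8, 2-methyl-3-(all-E-octaprenyl)-1,4-naphthoquinone | CC(C)=CCC/C(C)=C/CC/C(C)=C/CC/C(C)=C/CC/C(C)=C/CC/C(C)=C/CC/C(C)=C/CC/C(C)=C/CC1=C(C)C(=O)c2ccccc2C1=O | target

**Totals**
Total step count: 18.
Longest linear sequence: 14 steps (steps 1, 2, 3, 6, 7, 8, 9, 10, 13, 14, 15, 16, 17, 18, from geraniol through sulfone 12).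

**Three steps most likely to fail, with fallbacks**

Step 11 (SeO2 oxidation of the C20 ether 9). With four trisubstituted alkenes, internal allylic oxidation and over-oxidation compete, so the yield may be low. The fallback is a terminal bromohydrin/chain-rebuilding sequence that sets out from 9 and comes back at 13. NBS in THF/H2O at 0 °C gives the terminal 14-bromo-15-hydroxy bromohydrin F1. K2CO3 in MeOH closes it to the terminal 14,15-epoxide F2. HIO4·2H2O in THF/Et2O opens this to the 14,15-diol F3 (not isolated) and cleaves it, with loss of acetone, to the trisnor trienal F4. Wittig olefination with Ph3P=C(CH3)CO2Et in CH2Cl2 gives the ethyl (2E)-enoate F5, and DIBAL-H in toluene at −78 °C reduces it to 13.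

Step 14 (desulfonylation of the C40 sulfone 16). Hydride delivery to the wrong π-allyl terminus, or partial E/Z erosion, would give isomers that are hard to separate at C40. The fallback drops the sulfone coupling; it sets out from 10, uses bromide 14 from step 12, and comes back at 17. NCS/Me2S converts 10 into geranylgeranyl chloride F6. Activated barium (BaI2, lithium biphenylide, THF, −78 °C) turns this into geranylgeranylbarium chloride F7. This allylbarium couples α,α′-selectively with 14 at −78 °C, with retention of alkene geometry, to give 17 directly.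

Step 18 (quinone allylation). Possible problems are protodestannylation of 20, BF3-induced polyene cyclisation, and some loss of 2′E purity. The fallback replaces the stannane coupling by enolate alkylation of a masked quinone; it sets out from 21 and 19 and comes back at 23. Menadione and cyclopentadiene (EtOH, rt) give the endo Diels–Alder adduct F8. KOt-Bu in THF at 0 °C gives the potassium enolate F9, which is C-alkylated by chloride 19 (cat. NaI) on the exo face to the octaprenylated adduct F10. Heating F10 in toluene at 110 °C (retro-Diels–Alder) releases cyclopentadiene and gives 23.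

**Further compounds**
F1 | step 11 | (2E,6E,10E)-14-bromo-15-hydroxy-3,7,11,15-tetramethylhexadeca-2,6,10-trienyl TBDPS ether (racemic) | CC(C)(O)C(Br)CC/C(C)=C/CC/C(C)=C/CC/C(C)=C/CO[Si](c1ccccc1)(c1ccccc1)C(C)(C)C
F2 | step 11 | (2E,6E,10E)-14,15-epoxy-3,7,11,15-tetramethylhexadeca-2,6,10-trienyl TBDPS ether (racemic) | CC1(C)OC1CC/C(C)=C/CC/C(C)=C/CC/C(C)=C/CO[Si](c1ccccc1)(c1ccccc1)C(C)(C)C
F3 | step 11 | (2E,6E,10E)-14,15-dihydroxy-3,7,11,15-tetramethylhexadeca-2,6,10-trienyl TBDPS ether (racemic, not isolated) | CC(C)(O)C(O)CC/C(C)=C/CC/C(C)=C/CC/C(C)=C/CO[Si](c1ccccc1)(c1ccccc1)C(C)(C)C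
F4 | step 11 | (4E,8E,12E)-14-(tert-butyldiphenylsilyloxy)-4,8,12-trimethyltetradeca-4,8,12-trienal | O=CCC/C(C)=C/CC/C(C)=C/CC/C(C)=C/CO[Si](c1ccccc1)(c1ccccc1)C(C)(C)C
F5 | step 11 | ethyl (2E,6E,10E,14E)-16-(tert-butyldiphenylsilyloxy)-2,6,10,14-tetramethylhexadeca-2,6,10,14-tetraenoate | CCOC(=O)/C(C)=C/CC/C(C)=C/CC/C(C)=C/CC/C(C)=C/CO[Si](c1ccccc1)(c1ccccc1)C(C)(C)C
F6 | step 14 | (2E,6E,10E)-geranylgeranyl chloride | CC(C)=CCC/C(C)=C/CC/C(C)=C/CC/C(C)=C/CCl
F7 | step 14 | (2E,6E,10E)-geranylgeranylbarium chloride (not isolated) | CC(C)=CCC/C(C)=C/CC/C(C)=C/CC/C(C)=C/C[Ba]Cl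
F8 | step 18 | endo-4a-methyl-1,4,4a,9a-tetrahydro-1,4-methanoanthracene-9,10-dione (racemic, one enantiomer drawn) | C[C@]12C(=O)c3ccccc3C(=O)[C@H]1[C@H]1C=C[C@@H]2C1
F9 | step 18 | potassium enolate of F8 (not isolated, racemic) | C[C@]12C(=O)c3ccccc3C([O-])=C1[C@H]1C=C[C@@H]2C1.[K+]
F10 | step 18 | endo-4a-methyl-9a-(all-E-octaprenyl)-1,4,4a,9a-tetrahydro-1,4-methanoanthracene-9,10-dione (racemic, one enantiomer drawn) | C[C@]12C(=O)c3ccccc3C(=O)[C@@]1(C/C=C(C)/CC/C=C(C)/CC/C=C(C)/CC/C=C(C)/CC/C=C(C)/CC/C=C(C)/CC/C=C(C)/CCC=C(C)C)[C@H]1C=C[C@@H]2C1
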